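X reads 0.471 of G at 3.00 h, the last reading of Monday's run, and I carry this ratio of X over G, a reading with its scatter, through this flask.

- Monday's: L 0.47 M; the very flask that is asked about, followed so far
- flask: L 0.47 M; time 15 h

Monday's run (percent of the L charged)

| time / h | X / % | G / % | L / % |
|---|---|---|---|
| 0.250 | 1.8 | 9.1 | 87.7 |
| 0.417 | 3.1 | 15.6 | 80.0 |
| 0.833 | 7.1 | 23.4 | 64.4 |
| 1.50 | 11.2 | 30.2 | 42.5 |
| 3.00 | 17.9 | 38.0 | 6.3 |

(readings scatter by 0.5 percentage points)

- solid, in amounts per volume of the solution: L
- at the start none of L is in solution
- G means what is dissolved; the solid is not counted in it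

- X present at 15 h, in percent of the L charged
- G present at 15 h, in percent of the L charged

Turn the question round: for X to hold its level up to 15 h while G falls, the step from G to X would have to run one way. I take G as the source of X. The first readings then give that step a rate constant near 0.953 h⁻¹, which is X gained over the area under G up to 0.417 h. That is a forward half-life near 0.727 h, short against 15 h. Run one way, the step would add 49 percentage points of X between 1.50 h and 3.00 h, but the readings gain 6.7 points. So I read X as a pre-equilibrium with G: X should sit near 0.471 of G and fall with it.

The forecast gives 19 % of X, “provided X is stable”, and 0.4 % of G.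

This flask gives 2.59 % of X and 5.04 % of G, and 0.471 of that G is 2.37 %.

    G ⇌ X (K = 0.490, k = 0.886 h⁻¹)
    G ⇌ Q (K = 2.10, k = 0.181 h⁻¹)
    G ⇌ J (K = 289, k = 0.296 h⁻¹)
    L ⇌ G, rate k4*(cs4 - [G]) while solid is left; crystals form when [G] > cs4 (solubility = 0.300 M, k = 0.869 h⁻¹)

In this flask the forward half-life of G to X, 0.78 h, is short against 15 h, and the way back turns over 99 % of the forward one. Read at 2.5 d, a neighbouring flask with the same charge holds 0.817 % of G, so 0.471 gives 0.385 % of X; the computed X there is 0.407 %.

Readings and results were computed with constants of no real substance; the scatter is artificial.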